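**Retrosynthetic overview**

1. The guanine is cut last at C8: salicylaldehyde 30 plus 2,5,6-triaminopyrimidin-4(3H)-one closes the imidazole ring oxidatively; the aldehyde carbon comes from ortho-formylation of the ring A phenol 28.
2. The strategy rests on ring B, the 1,4-phenylene whose C4' carries only the ether oxygen and whose C1' carries only the CH2, bridged para inside the 14-membered ring (ring B C1'–C4', O, ring A C3–C2–C1, CH2, piperazine C5–N4–C3–C2, CH2); this bent arene is grown, not bought.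
3. Ring B and the macrocycle are cut together at C4'–C5' and C3'–C2': an intramolecular Diels–Alder reaction of a 5-substituted 2-pyrone with an aryl ethynyl ether in 25, then loss of CO2.
4. Precursor 25 is a cis-2,5-disubstituted N,N'-di-Boc piperazine; the pyron-5-ylmethyl arm comes from a serine-derived alkylzinc and 5-bromo-2-pyrone, the ethynyl ether from the ring A 3-OH via its dichlorovinyl ether.
5. The piperazine comes from LiAlH4 reduction of the diketopiperazine of L-serine and a 4-O-benzyl-3-hydroxy-L-phenylalanine made from 3-iodo-L-tyrosine (both stereocentres from the chiral pool). Ring order: ring A (bought), diketopiperazine, piperazine, ring B with the 14-membered ring, imidazole ring of the guanine.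

Key step: step 15

Assumption (chemistry): tert-butyl carbamates and a benzyl ether are used on the key-step compounds, so that the carbamates survive n-BuLi and the phenol can be freed without touching them; this limits the cycloaddition to about 150 °C. The triamine is used as its commercial sulfate and the target is isolated as the free base.

**Route**

Step 1
Reactants: 1 3-iodo-L-tyrosine
Product: 2 methyl 3-iodo-L-tyrosinate hydrochloride
Conditions: SOCl2, MeOH, 0 °C to reflux
Reagents that add atoms: methanol CO; thionyl chloride O=S(Cl)Cl (source of the chloride of the salt)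
Why: Acid-mediated esterification with HCl made in situ should give the ester salt without touching the α-centre or the phenol.

Step 2
Reactants: 3 N-Boc-L-serine
Product: 5 N-Boc-O-(triisopropylsilyl)-L-serine, via bis-silyl compound 4 (not isolated)
Conditions: TIPSCl (2.2 equiv), imidazole, DMF, rt; then K2CO3, MeOH/H2O, rt; acidify to pH 4
Reagents that add atoms: chlorotriisopropylsilane CC(C)[Si](Cl)(C(C)C)C(C)C
Why: Imidazole-promoted silylation covers the primary alcohol, and the much more labile silyl ester is cleaved by mild carbonate solvolysis, leaving a silyl ether chosen to tolerate the acid, hydride and organolithium steps ahead.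

Step 3
Reactants: 2 methyl 3-iodo-L-tyrosinate hydrochloride; 5 N-Boc-O-(triisopropylsilyl)-L-serine
Product: 6 methyl N-[N-Boc-O-(triisopropylsilyl)-L-seryl]-3-iodo-L-tyrosinate
Conditions: EDC·HCl, HOBt, N-methylmorpholine, CH2Cl2/DMF, 0 °C to rt
Reagents that add atoms: none
Why: Carbodiimide/HOBt amide coupling of a urethane-protected acid should proceed without racemisation, the amine being far more nucleophilic than the free phenol.

Step 4
Reactants: 6 methyl N-[N-Boc-O-(triisopropylsilyl)-L-seryl]-3-iodo-L-tyrosinate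
Product: 7 methyl N-[N-Boc-O-(triisopropylsilyl)-L-seryl]-O-benzyl-3-iodo-L-tyrosinate
Conditions: BnBr, K2CO3, DMF, rt
Reagents that add atoms: benzyl bromide BrCc1ccccc1
Why: Williamson etherification is selective because only the phenol is deprotonated by carbonate; this oxygen becomes the free phenol of the target.

Step 5
Reactants: 7 methyl N-[N-Boc-O-(triisopropylsilyl)-L-seryl]-O-benzyl-3-iodo-L-tyrosinate
Product: 9 methyl N-[N-Boc-O-(triisopropylsilyl)-L-seryl]-O-benzyl-3-hydroxy-L-tyrosinate, via pinacol boronate 8 (not isolated)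
Conditions: B2pin2, PdCl2(dppf), KOAc, DMSO, 80 °C; then 30% H2O2, NaHCO3, THF/H2O, 0 °C to rt
Reagents that add atoms: bis(pinacolato)diboron CC1(C)OB(OC1(C)C)B1OC(C)(C)C(C)(C)O1 (boron of 8 only); hydrogen peroxide OO (oxygen of 9)
Why: Miyaura borylation of the aryl iodide followed by oxidation of the C–B bond places the hydroxyl exactly at ring A C3, the later ether oxygen.

Step 6
Reactants: 9 methyl N-[N-Boc-O-(triisopropylsilyl)-L-seryl]-O-benzyl-3-hydroxy-L-tyrosinate
Product: 11 (3S,6S)-3-[(4-benzyloxy-3-hydroxyphenyl)methyl]-6-[(triisopropylsilyloxy)methyl]piperazine-2,5-dione, via amine trifluoroacetate 10 (not isolated)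
Conditions: TFA/CH2Cl2 (1:4), anisole, 0 °C; evaporate; then N-methylmorpholine, AcOH (cat.), 2-butanol/toluene, 90 °C
Reagents that add atoms: trifluoroacetic acid OC(=O)C(F)(F)F (counter-ion of 10 only)
Why: Acidolysis of the Boc group and intramolecular aminolysis of the methyl ester (diketopiperazine formation) under a weakly buffered medium should close the cis-diketopiperazine without epimerisation.

Step 7
Reactants: 11 (3S,6S)-3-[(4-benzyloxy-3-hydroxyphenyl)methyl]-6-[(triisopropylsilyloxy)methyl]piperazine-2,5-dione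
Product: 12 (2R,5S)-2-[(triisopropylsilyloxy)methyl]-5-[(4-benzyloxy-3-hydroxyphenyl)methyl]piperazine
Conditions: LiAlH4, THF, reflux; aq potassium sodium tartrate work-up
Reagents that add atoms: none
Why: Hydride reduction of both lactams to amines leaves the two stereocentres untouched (the R descriptor at C2 is only a priority change), and the hindered silyl ether and the benzyl ether should survive.

Step 8
Reactants: 12 (2R,5S)-2-[(triisopropylsilyloxy)methyl]-5-[(4-benzyloxy-3-hydroxyphenyl)methyl]piperazine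
Product: 13 di-tert-butyl (2S,5R)-2-[(4-benzyloxy-3-hydroxyphenyl)methyl]-5-[(triisopropylsilyloxy)methyl]piperazine-1,4-dicarboxylate
Conditions: Boc2O (2.3 equiv), NaHCO3, THF/H2O, rt
Reagents that add atoms: di-tert-butyl dicarbonate CC(C)(C)OC(=O)OC(=O)OC(C)(C)C
Why: Carbamate formation on the two secondary amines is much faster than acylation of the phenol under bicarbonate, so the phenol stays free.

Step 9
Reactants: 13 di-tert-butyl (2S,5R)-2-[(4-benzyloxy-3-hydroxyphenyl)methyl]-5-[(triisopropylsilyloxy)methyl]piperazine-1,4-dicarboxylate; 14 trichloroethylene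
Product: 15 di-tert-butyl (2S,5R)-2-{[4-benzyloxy-3-((E)-1,2-dichlorovinyloxy)phenyl]methyl}-5-[(triisopropylsilyloxy)methyl]piperazine-1,4-dicarboxylate
Conditions: K2CO3, DMF, 70 °C
Reagents that add atoms: none
Why: Carbonate converts trichloroethylene into dichloroacetylene, to which the phenoxide adds in anti fashion to give the E-dichlorovinyl ether (the standard entry to aryl ynol ethers).

Step 10
Reactants: 15 di-tert-butyl (2S,5R)-2-{[4-benzyloxy-3-((E)-1,2-dichlorovinyloxy)phenyl]methyl}-5-[(triisopropylsilyloxy)methyl]piperazine-1,4-dicarboxylate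
Product: 18 di-tert-butyl (2S,5R)-2-[(4-benzyloxy-3-ethynyloxyphenyl)methyl]-5-[(triisopropylsilyloxy)methyl]piperazine-1,4-dicarboxylate, via chloroethynyl ether 16 (not isolated), via lithium acetylide 17 (not isolated)
Conditions: n-BuLi (2.3 equiv), THF, −78 to −50 °C; then H2O, −78 °C
Reagents that add atoms: n-butyllithium [Li]CCCC (lithium of 17 only)
Why: Deprotonation and loss of LiCl give the chloroalkyne, lithium–chlorine exchange gives the acetylide and protonation the terminal ynol ether, while tert-butyl carbamates, the silyl ether and the benzyl ether are inert to n-BuLi at −78 °C.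

Step 11
Reactants: 18 di-tert-butyl (2S,5R)-2-[(4-benzyloxy-3-ethynyloxyphenyl)methyl]-5-[(triisopropylsilyloxy)methyl]piperazine-1,4-dicarboxylate
Product: 19 di-tert-butyl (2S,5R)-2-[(4-benzyloxy-3-ethynyloxyphenyl)methyl]-5-(hydroxymethyl)piperazine-1,4-dicarboxylate
Conditions: TBAF, THF, 0 °C to rt
Reagents that add atoms: none
Why: Fluoride desilylation is a basic, acid-free deprotection, so the acid-sensitive ynol ether should survive.

Step 12
Reactants: 19 di-tert-butyl (2S,5R)-2-[(4-benzyloxy-3-ethynyloxyphenyl)methyl]-5-(hydroxymethyl)piperazine-1,4-dicarboxylate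
Product: 21 di-tert-butyl (2S,5R)-2-[(4-benzyloxy-3-ethynyloxyphenyl)methyl]-5-(iodomethyl)piperazine-1,4-dicarboxylate, via mesylate 20 (not isolated)
Conditions: MsCl, Et3N, THF, 0 °C; then NaI, acetone, 45 °C
Reagents that add atoms: methanesulfonyl chloride CS(=O)(=O)Cl (in 20 only); sodium iodide [Na+].[I-]
Why: Sulfonylation followed by Finkelstein displacement makes the primary iodide without any electrophilic iodine reagent, which would add to the electron-rich alkyne.

Step 13
Reactants: 22 coumalic acid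
Product: 23 5-bromo-2H-pyran-2-one
Conditions: NBS, LiOAc (cat.), MeCN/H2O, rt
Reagents that add atoms: N-bromosuccinimide O=C1CCC(=O)N1Br
Why: Hunsdiecker-type bromodecarboxylation (ipso-bromination at the enol-ether-like C5, then loss of CO2) is an established one-step entry to 5-bromo-2-pyrone.

Step 14
Reactants: 21 di-tert-butyl (2S,5R)-2-[(4-benzyloxy-3-ethynyloxyphenyl)methyl]-5-(iodomethyl)piperazine-1,4-dicarboxylate; 23 5-bromo-2H-pyran-2-one
Product: 25 di-tert-butyl (2S,5S)-2-[(4-benzyloxy-3-ethynyloxyphenyl)methyl]-5-[(2-oxo-2H-pyran-5-yl)methyl]piperazine-1,4-dicarboxylate, via alkylzinc iodide 24 (not isolated)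
Conditions: Zn dust (I2-activated), DMF, rt; then 23, Pd2(dba)3 (2.5 mol %), SPhos (10 mol %), rt to 35 °C
Reagents that add atoms: zinc [Zn] (in 24 only)
Why: Zinc insertion into the primary C–I bond gives a carbamate-stabilised β-amino alkylzinc of the serine type, which undergoes Negishi coupling with the alkenyl bromide under zerovalent palladium at near-ambient temperature without touching the stereocentre.

Step 15
Reactants: 25 di-tert-butyl (2S,5S)-2-[(4-benzyloxy-3-ethynyloxyphenyl)methyl]-5-[(2-oxo-2H-pyran-5-yl)methyl]piperazine-1,4-dicarboxylate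
Product: 27 N,N'-di-Boc O-benzyl macrocyclic diaryl ether piperazine (14-membered ring; ring A carries OBn at C4 and the ether oxygen at C3), via bridged lactone 26 (not isolated)
Conditions: o-xylene (1 mM, syringe-pump addition), BHT, solid K2CO3, 140 °C, Ar
Reagents that add atoms: none
Why: An inverse-electron-demand intramolecular (4+2) cycloaddition of the 2-pyrone (diene C3–C6) with the electron-rich ynol ether gives bridged lactone 26, which loses CO2 by retro-(4+2) reaction; the closest known reaction type is the intramolecular 2-pyrone/alkyne Diels–Alder–decarboxylation used to make strained para-bridged arenes. Ring B closes as a six-membered ring by the cycloaddition itself (alkyne O-bearing carbon to pyrone C3, terminal carbon to pyrone C6), and the 14-membered ring closes at the same time through the ten-atom tether from pyrone C5 to the O-bearing alkyne carbon (a type 2 intramolecular Diels–Alder macrocyclisation giving a bridged adduct). No new stereocentre remains: the two bridgeheads of 26 vanish on aromatisation, and the piperazine centres are remote and not epimerisable under neutral heat. The step needs para and not meta closure, which the tether alone does not enforce; the polarised ynol ether should put its nucleophilic terminal carbon on the electrophilic C6 and its oxygen-bearing carbon on C3, placing O para to the CH2 on C5, whereas the meta mode is polarity-mismatched. It also needs ring closure to beat oligomerisation, which high dilution with slow addition should secure, helped by the two carbamates, which should push both arms pseudoaxial on the same face of the piperazine. The strain is paid late, because 26 is not planar and the macrocycle forms before any flat arene has to bend, and the loss of CO2 is irreversible.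

Step 16
Reactants: 27 N,N'-di-Boc O-benzyl macrocyclic diaryl ether piperazine
Product: 28 N,N'-di-Boc macrocyclic phenol (ring A C4–OH)
Conditions: H2 (1 atm), 10% Pd/C, EtOAc/EtOH, rt
Reagents that add atoms: none
Why: Hydrogenolysis cleaves only the benzyl ether; diaryl ether and tert-butyl carbamates are inert.

Step 17
Reactants: 28 N,N'-di-Boc macrocyclic phenol
Product: 30 N,N'-di-Boc macrocyclic salicylaldehyde (CHO at ring A C5), via hydroxymethyl phenol 29 (not isolated)
Conditions: MgCl2, Et3N, (CH2O)n, MeCN, reflux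
Reagents that add atoms: paraformaldehyde, as formaldehyde C=O
Why: Magnesium-phenoxide-directed ortho-formylation (hydroxymethylation, then hydride transfer to a second formaldehyde) can only occur at C5, the one free ortho position, since C3 carries the aryloxy group and the para position the CH2.

Step 18
Reactants: 30 N,N'-di-Boc macrocyclic salicylaldehyde; 31 2,5,6-triaminopyrimidin-4(3H)-one sulfate
Product: 34 N,N'-di-Boc guanipiperazine A, via Schiff base 32 (not isolated), via dihydropurine 33 (not isolated)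
Conditions: NaOAc, DMSO, 60 °C, N2; then FeCl3 (10 mol %), air, 90 °C
Reagents that add atoms: none
Why: In this Traube-type oxidative condensation the most nucleophilic 5-amino group forms the imine, the 6-amino group closes the five-membered ring onto it and aerobic dehydrogenation gives the 8-arylguanine.

Step 19
Reactants: 34 N,N'-di-Boc guanipiperazine A
Product: 35 guanipiperazine A
Conditions: TFA/CH2Cl2 (1:2), anisole, rt; then aq NH3
Reagents that add atoms: none
Why: Acidolysis removes both tert-butyl carbamates (anisole traps the tert-butyl cation away from the electron-rich phenol), and neutralisation gives the free base with both (S) centres intact.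

**Compound list**

1 | 3-iodo-L-tyrosine | N[C@@H](Cc1ccc(O)c(I)c1)C(=O)O | starting material
2 | methyl 3-iodo-L-tyrosinate hydrochloride | Cl.N[C@@H](Cc1ccc(O)c(I)c1)C(=O)OC | intermediate
3 | N-Boc-L-serine | CC(C)(C)OC(=O)N[C@@H](CO)C(=O)O | starting material
4 | triisopropylsilyl N-Boc-O-(triisopropylsilyl)-L-serinate | CC(C)(C)OC(=O)N[C@@H](CO[Si](C(C)C)(C(C)C)C(C)C)C(=O)O[Si](C(C)C)(C(C)C)C(C)C | intermediate
5 | N-Boc-O-(triisopropylsilyl)-L-serine | CC(C)(C)OC(=O)N[C@@H](CO[Si](C(C)C)(C(C)C)C(C)C)C(=O)O | intermediate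
6 | methyl N-[N-Boc-O-(triisopropylsilyl)-L-seryl]-3-iodo-L-tyrosinate | CC(C)(C)OC(=O)N[C@@H](CO[Si](C(C)C)(C(C)C)C(C)C)C(=O)N[C@@H](Cc1ccc(O)c(I)c1)C(=O)OC | intermediate
7 | methyl N-[N-Boc-O-(triisopropylsilyl)-L-seryl]-O-benzyl-3-iodo-L-tyrosinate | CC(C)(C)OC(=O)N[C@@H](CO[Si](C(C)C)(C(C)C)C(C)C)C(=O)N[C@@H](Cc1ccc(OCc2ccccc2)c(I)c1)C(=O)OC | intermediate
8 | pinacol boronate of 7 (Bpin in place of iodine) | CC(C)(C)OC(=O)N[C@@H](CO[Si](C(C)C)(C(C)C)C(C)C)C(=O)N[C@@H](Cc1ccc(OCc2ccccc2)c(B2OC(C)(C)C(C)(C)O2)c1)C(=O)OC | intermediate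
9 | methyl N-[N-Boc-O-(triisopropylsilyl)-L-seryl]-O-benzyl-3-hydroxy-L-tyrosinate | CC(C)(C)OC(=O)N[C@@H](CO[Si](C(C)C)(C(C)C)C(C)C)C(=O)N[C@@H](Cc1ccc(OCc2ccccc2)c(O)c1)C(=O)OC | intermediate
10 | amine trifluoroacetate of the dipeptide ester | N[C@@H](CO[Si](C(C)C)(C(C)C)C(C)C)C(=O)N[C@@H](Cc1ccc(OCc2ccccc2)c(O)c1)C(=O)OC.OC(=O)C(F)(F)F | intermediate
11 | (3S,6S)-3-[(4-benzyloxy-3-hydroxyphenyl)methyl]-6-[(triisopropylsilyloxy)methyl]piperazine-2,5-dione | N1[C@@H](CO[Si](C(C)C)(C(C)C)C(C)C)C(=O)N[C@@H](Cc2ccc(OCc3ccccc3)c(O)c2)C1=O | intermediate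
12 | (2R,5S)-2-[(triisopropylsilyloxy)methyl]-5-[(4-benzyloxy-3-hydroxyphenyl)methyl]piperazine | N1[C@@H](CO[Si](C(C)C)(C(C)C)C(C)C)CN[C@@H](Cc2ccc(OCc3ccccc3)c(O)c2)C1 | intermediate
13 | di-tert-butyl (2S,5R)-2-[(4-benzyloxy-3-hydroxyphenyl)methyl]-5-[(triisopropylsilyloxy)methyl]piperazine-1,4-dicarboxylate | CC(C)(C)OC(=O)N1[C@@H](CO[Si](C(C)C)(C(C)C)C(C)C)CN(C(=O)OC(C)(C)C)[C@@H](Cc2ccc(OCc3ccccc3)c(O)c2)C1 | intermediate
14 | trichloroethylene | ClC=C(Cl)Cl | starting material
15 | (E)-1,2-dichlorovinyl ether of 13 | CC(C)(C)OC(=O)N1[C@@H](CO[Si](C(C)C)(C(C)C)C(C)C)CN(C(=O)OC(C)(C)C)[C@@H](Cc2ccc(OCc3ccccc3)c(O/C(Cl)=C\Cl)c2)C1 | intermediate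
16 | chloroethynyl ether | CC(C)(C)OC(=O)N1[C@@H](CO[Si](C(C)C)(C(C)C)C(C)C)CN(C(=O)OC(C)(C)C)[C@@H](Cc2ccc(OCc3ccccc3)c(OC#CCl)c2)C1 | intermediate
17 | lithium aryloxyacetylide | CC(C)(C)OC(=O)N1[C@@H](CO[Si](C(C)C)(C(C)C)C(C)C)CN(C(=O)OC(C)(C)C)[C@@H](Cc2ccc(OCc3ccccc3)c(OC#C[Li])c2)C1 | intermediate
18 | di-tert-butyl (2S,5R)-2-[(4-benzyloxy-3-ethynyloxyphenyl)methyl]-5-[(triisopropylsilyloxy)methyl]piperazine-1,4-dicarboxylate | CC(C)(C)OC(=O)N1[C@@H](CO[Si](C(C)C)(C(C)C)C(C)C)CN(C(=O)OC(C)(C)C)[C@@H](Cc2ccc(OCc3ccccc3)c(OC#C)c2)C1 | intermediate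
19 | di-tert-butyl (2S,5R)-2-[(4-benzyloxy-3-ethynyloxyphenyl)methyl]-5-(hydroxymethyl)piperazine-1,4-dicarboxylate | CC(C)(C)OC(=O)N1[C@@H](CO)CN(C(=O)OC(C)(C)C)[C@@H](Cc2ccc(OCc3ccccc3)c(OC#C)c2)C1 | intermediate
20 | mesylate of 19 | CC(C)(C)OC(=O)N1[C@@H](COS(C)(=O)=O)CN(C(=O)OC(C)(C)C)[C@@H](Cc2ccc(OCc3ccccc3)c(OC#C)c2)C1 | intermediate
21 | di-tert-butyl (2S,5R)-2-[(4-benzyloxy-3-ethynyloxyphenyl)methyl]-5-(iodomethyl)piperazine-1,4-dicarboxylate | CC(C)(C)OC(=O)N1[C@@H](CI)CN(C(=O)OC(C)(C)C)[C@@H](Cc2ccc(OCc3ccccc3)c(OC#C)c2)C1 | intermediate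
22 | coumalic acid (2-oxo-2H-pyran-5-carboxylic acid) | O=C(O)c1ccc(=O)oc1 | starting material
23 | 5-bromo-2H-pyran-2-one | O=c1ccc(Br)co1 | intermediate
24 | alkylzinc iodide from 21 | CC(C)(C)OC(=O)N1[C@@H](C[Zn]I)CN(C(=O)OC(C)(C)C)[C@@H](Cc2ccc(OCc3ccccc3)c(OC#C)c2)C1 | intermediate
25 | di-tert-butyl (2S,5S)-2-[(4-benzyloxy-3-ethynyloxyphenyl)methyl]-5-[(2-oxo-2H-pyran-5-yl)methyl]piperazine-1,4-dicarboxylate | CC(C)(C)OC(=O)N1[C@@H](Cc2ccc(=O)oc2)CN(C(=O)OC(C)(C)C)[C@@H](Cc2ccc(OCc3ccccc3)c(OC#C)c2)C1 | intermediate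
26 | bridged bicyclic lactone adduct (2-oxabicyclo[2.2.2]octadienone inside the macrocycle; bridgehead configuration not defined) | c1ccccc1COc1ccc2cc1OC1=CC3OC(=O)C1C=C3C[C@H]1CN(C(=O)OC(C)(C)C)[C@H](CN1C(=O)OC(C)(C)C)C2 | intermediate
27 | N,N'-di-Boc O-benzyl macrocyclic diaryl ether piperazine | c1ccccc1COc1ccc2cc1Oc1ccc(cc1)C[C@H]1CN(C(=O)OC(C)(C)C)[C@H](CN1C(=O)OC(C)(C)C)C2 | intermediate
28 | N,N'-di-Boc macrocyclic phenol | Oc1ccc2cc1Oc1ccc(cc1)C[C@H]1CN(C(=O)OC(C)(C)C)[C@H](CN1C(=O)OC(C)(C)C)C2 | intermediate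
29 | ortho-hydroxymethyl phenol | OCc1cc2cc(c1O)Oc1ccc(cc1)C[C@H]1CN(C(=O)OC(C)(C)C)[C@H](CN1C(=O)OC(C)(C)C)C2 | intermediate
30 | N,N'-di-Boc macrocyclic salicylaldehyde | O=Cc1cc2cc(c1O)Oc1ccc(cc1)C[C@H]1CN(C(=O)OC(C)(C)C)[C@H](CN1C(=O)OC(C)(C)C)C2 | intermediate
31 | 2,5,6-triaminopyrimidin-4(3H)-one sulfate | Nc1nc(N)c(N)c(=O)[nH]1.OS(=O)(=O)O | starting material
32 | Schiff base at the 5-amino group | Nc1nc(N)c(/N=C/c2cc3cc(c2O)Oc2ccc(cc2)C[C@H]2CN(C(=O)OC(C)(C)C)[C@H](CN2C(=O)OC(C)(C)C)C3)c(=O)[nH]1 | intermediate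
33 | 7,8-dihydropurine (C8 configuration not defined) | Nc1nc2NC(c3cc4cc(c3O)Oc3ccc(cc3)C[C@H]3CN(C(=O)OC(C)(C)C)[C@H](CN3C(=O)OC(C)(C)C)C4)Nc2c(=O)[nH]1 | intermediate
34 | N,N'-di-Boc guanipiperazine A | Nc1nc2nc(-c3cc4cc(c3O)Oc3ccc(cc3)C[C@H]3CN(C(=O)OC(C)(C)C)[C@H](CN3C(=O)OC(C)(C)C)C4)[nH]c2c(=O)[nH]1 | intermediate
35 | guanipiperazine A | Nc1nc2nc(-c3cc4cc(c3O)Oc3ccc(cc3)C[C@H]3CN[C@H](CN3)C4)[nH]c2c(=O)[nH]1 | target

**Step count and risks**

Total: 19 steps. Longest linear sequence: 17 steps from 3-iodo-L-tyrosine (steps 1, 3 to 12, 14 to 19); steps 2 and 13 are side branches.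

Most likely to fail:

1. Step 15. Intermolecular cycloaddition and oligomerisation may outrun ring closure; the ynol ether may decompose thermally or be hydrated before it reacts; closure may occur in the meta sense; the carbamates may be lost if more than about 150 °C is needed. The fallback makes the same macrocycle by the known intramolecular Ullmann diaryl ether closure and sets out from 13. Acetylation (Ac2O, pyridine) would give the aryl acetate F1; HF·pyridine in THF/pyridine would free the primary alcohol F2; I2, PPh3 and imidazole would give the iodide F3; zinc insertion in DMF would give the alkylzinc iodide F4, which would be coupled with 1-bromo-4-iodobenzene (Pd2(dba)3, SPhos, reaction at the C–I bond) to the 4-bromobenzyl piperazine F5; K2CO3 in MeOH would unmask the bromo phenol F6; CuI, N,N-dimethylglycine and Cs2CO3 in dioxane at 100 °C and 2 mM would then join the ring A oxygen to ring B C4'. The fallback comes back to the route at 27.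

2. Step 14. The alkylzinc may lose the carbamate nitrogen by β-elimination, may be protonated by the alkyne C–H, or the ynol ether may be consumed by carbopalladation and oligomerisation at palladium. The fallback masks the alkyne during the organometallic step and sets out from 21. Treatment with LiN(SiMe3)2 in the presence of TMSCl (THF, −78 °C) would give the C-silylated ynol ether iodide F7; zinc insertion would give its alkylzinc iodide F8; Negishi coupling with 23 under the same catalyst would give the silyl-capped pyrone F9; TBAF (1 equiv, THF, −78 °C, neutral quench) would remove the alkynyl silicon. The fallback comes back to the route at 25.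

3. Step 18. The free triamine or the electron-rich phenol may be oxidised by air before ring closure, the dihydropurine may not be dehydrogenated cleanly, and the pyrimidine salt may dissolve poorly. The fallback avoids any oxidation at the ring-closing stage and sets out from 30. Pinnick oxidation (NaClO2, NaH2PO4, 2-methyl-2-butene) would give the salicylic acid F10; EDC/HOBt coupling with 31 (neutralised with NaOAc) at the 5-amino group would give the 5-aroylamino pyrimidinone F11; base-mediated cyclodehydration (aq NaOH/EtOH, reflux), the classical Traube closure, would form the imidazole ring. The fallback comes back to the route at 34.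

**Further compounds**

F1 | step 15 | aryl acetate of 13 | CC(C)(C)OC(=O)N1[C@@H](CO[Si](C(C)C)(C(C)C)C(C)C)CN(C(=O)OC(C)(C)C)[C@@H](Cc2ccc(OCc3ccccc3)c(OC(C)=O)c2)C1
F2 | step 15 | primary alcohol (aryl acetate) | CC(C)(C)OC(=O)N1[C@@H](CO)CN(C(=O)OC(C)(C)C)[C@@H](Cc2ccc(OCc3ccccc3)c(OC(C)=O)c2)C1
F3 | step 15 | iodide (aryl acetate) | CC(C)(C)OC(=O)N1[C@@H](CI)CN(C(=O)OC(C)(C)C)[C@@H](Cc2ccc(OCc3ccccc3)c(OC(C)=O)c2)C1
F4 | step 15 | alkylzinc iodide (aryl acetate) | CC(C)(C)OC(=O)N1[C@@H](C[Zn]I)CN(C(=O)OC(C)(C)C)[C@@H](Cc2ccc(OCc3ccccc3)c(OC(C)=O)c2)C1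
F5 | step 15 | 4-bromobenzyl piperazine (aryl acetate) | CC(C)(C)OC(=O)N1[C@@H](Cc2ccc(Br)cc2)CN(C(=O)OC(C)(C)C)[C@@H](Cc2ccc(OCc3ccccc3)c(OC(C)=O)c2)C1
F6 | step 15 | bromo phenol | CC(C)(C)OC(=O)N1[C@@H](Cc2ccc(Br)cc2)CN(C(=O)OC(C)(C)C)[C@@H](Cc2ccc(OCc3ccccc3)c(O)c2)C1
F7 | step 14 | C-silylated ynol ether iodide | CC(C)(C)OC(=O)N1[C@@H](CI)CN(C(=O)OC(C)(C)C)[C@@H](Cc2ccc(OCc3ccccc3)c(OC#C[Si](C)(C)C)c2)C1
F8 | step 14 | alkylzinc iodide of F7 | CC(C)(C)OC(=O)N1[C@@H](C[Zn]I)CN(C(=O)OC(C)(C)C)[C@@H](Cc2ccc(OCc3ccccc3)c(OC#C[Si](C)(C)C)c2)C1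
F9 | step 14 | silyl-capped pyrone | CC(C)(C)OC(=O)N1[C@@H](Cc2ccc(=O)oc2)CN(C(=O)OC(C)(C)C)[C@@H](Cc2ccc(OCc3ccccc3)c(OC#C[Si](C)(C)C)c2)C1
F10 | step 18 | salicylic acid | O=C(O)c1cc2cc(c1O)Oc1ccc(cc1)C[C@H]1CN(C(=O)OC(C)(C)C)[C@H](CN1C(=O)OC(C)(C)C)C2
F11 | step 18 | 5-aroylamino pyrimidinone | Nc1nc(N)c(NC(=O)c2cc3cc(c2O)Oc2ccc(cc2)C[C@H]2CN(C(=O)OC(C)(C)C)[C@H](CN2C(=O)OC(C)(C)C)C3)c(=O)[nH]1
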